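The plan cuts the C7–C8 bond, which joins the carbinol carbon C7 on ring A (3,4,5-trimethoxyphenyl) to C8, the carbon that carries the ring B aryloxy oxygen; with C9 raised to an acyl carbon this pair is an aldol retron. A magnesium-catalysed, auxiliary-controlled anti aldol between an aryloxyacetyl imide and 3,4,5-trimethoxybenzaldehyde forms this bond and both stereocentres in one operation and joins the two aryl halves; no ring is formed. The precursor is the (R)-4-benzyloxazolidinone imide of (4-allyl-2,6-dimethoxyphenoxy)acetic acid, made in three steps from 4-allyl-2,6-dimethoxyphenol. Afterwards the acyl carbon C9 is reduced in three steps to the methyl group.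

Key step: step 4

Assumption: neolignan numbering is used (C7 benzylic carbinol on ring A, C8 ether carbon, C9 methyl; ring B is the 4-allyl-2,6-dimethoxyphenyl ring), and the four starting materials and both enantiomers of 4-benzyloxazolidin-2-one are taken as commercial.

Remark on stereochemistry: the target is the erythro (7S,8R) isomer, which corresponds to an anti aldol adduct. In the aldol adduct the same arrangement at C8 is written S, because the acyl carbon ranks above C7; once C9 is a methyl group it reads R.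

Step 1
Reactants: 1 4-allyl-2,6-dimethoxyphenol; 2 ethyl bromoacetate
Product: 3 ethyl 2-(4-allyl-2,6-dimethoxyphenoxy)acetate
Conditions: K2CO3, acetone, reflux
Reagents that add atoms: none
Why: Williamson ether synthesis, in which the phenoxide formed by K2CO3 displaces bromide from the activated α-bromo ester by SN2, the two ortho methoxy groups slowing but not blocking O-alkylation, and no stereocentre is formed.

Step 2
Reactants: 3 ethyl 2-(4-allyl-2,6-dimethoxyphenoxy)acetate
Product: 4 2-(4-allyl-2,6-dimethoxyphenoxy)acetic acid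
Conditions: LiOH·H2O, THF/H2O, rt; then 1 M HCl
Reagents that add atoms: lithium hydroxide, [Li+].[OH-]
Why: Saponification of an unhindered ethyl ester by acyl–oxygen cleavage at room temperature, mild enough to leave the allyl group unisomerised, with no stereocentre involved.

Step 3
Reactants: 4 2-(4-allyl-2,6-dimethoxyphenoxy)acetic acid; 5 (R)-4-benzyloxazolidin-2-one
Product: 7 (R)-3-[2-(4-allyl-2,6-dimethoxyphenoxy)acetyl]-4-benzyloxazolidin-2-one, via mixed pivalic anhydride 6 (not isolated)
Conditions: PivCl, Et3N, THF, −20 °C; then 5, LiCl, −20 °C to rt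
Reagents that add atoms: pivaloyl chloride, CC(C)(C)C(=O)Cl (its pivaloyl group stays in 6 only and is absent from 7)
Why: Mixed-anhydride N-acylation of the oxazolidinone promoted by LiCl and Et3N, in which the nitrogen attacks the less hindered and more electrophilic aryloxyacetyl carbonyl of 6, so that no organolithium base meets the allylarene and the auxiliary stereocentre is untouched.

Step 4
Reactants: 7 (R)-3-[2-(4-allyl-2,6-dimethoxyphenoxy)acetyl]-4-benzyloxazolidin-2-one; 8 3,4,5-trimethoxybenzaldehyde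
Product: 10 (R)-3-[(2S,3S)-2-(4-allyl-2,6-dimethoxyphenoxy)-3-hydroxy-3-(3,4,5-trimethoxyphenyl)propanoyl]-4-benzyloxazolidin-2-one, via O-trimethylsilyl aldol adduct 9 (not isolated)
Conditions: MgCl2 (20 mol%), Et3N, Me3SiCl, EtOAc, rt; then 1 M HCl, THF, 0 °C
Reagents that add atoms: chlorotrimethylsilane, C[Si](C)(C)Cl (its Me3Si group stays in 9 only and is absent from 10)
Why: MgCl2 and Et3N soft-enolise imide 7 to a magnesium Z-enolate in which the metal bridges the enolate oxygen and the oxazolidinone carbonyl, this enolate adds to the non-enolisable aldehyde 8, and Me3SiCl silylates the magnesium aldolate, which releases the metal for the next turnover and shuts off retro-aldol reversal. The closest known reaction type is the magnesium halide-catalysed direct anti aldol of N-acyl-4-benzyloxazolidinones with aromatic aldehydes, applied here to an aryloxyacetyl acyl group whose α-oxygen raises the acidity of the C8 hydrogens and so favours the soft enolisation. No ring is closed; the step forms the single C7–C8 bond. C8 is fixed by the (R)-benzyl group of the auxiliary, which screens one face of the chelated enolate, and C7 is fixed by the closed boat-like transition state through which aromatic aldehydes give the anti (erythro) adduct. The step needs the anti relationship together with the correct enolate face: the rigid chelate secures the face, and the aromatic partner, whose 3,4,5-trimethoxy pattern leaves the carbonyl group about as electrophilic as that of benzaldehyde, is the aldehyde class for which the anti preference is established. Dilute aqueous HCl in THF then cleaves the Me3Si ether without exposing the electron-rich benzylic carbinol to an acidic alcohol solvent, in which it could form a benzylic ether.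

Step 5
Reactants: 10 (R)-3-[(2S,3S)-2-(4-allyl-2,6-dimethoxyphenoxy)-3-hydroxy-3-(3,4,5-trimethoxyphenyl)propanoyl]-4-benzyloxazolidin-2-one
Product: 11 (1S,2R)-2-(4-allyl-2,6-dimethoxyphenoxy)-1-(3,4,5-trimethoxyphenyl)propane-1,3-diol
Conditions: LiBH4, H2O (1 equiv), THF, 0 °C
Reagents that add atoms: none
Why: Reductive cleavage of the N-acyloxazolidinone with LiBH4, in which hydride attacks the exocyclic imide carbonyl (activated by the α-aryloxy group and by lithium chelation) and then the released aldehyde, giving the C9 primary alcohol and returning the auxiliary while C7 and C8 are not touched.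

Step 6
Reactants: 11 (1S,2R)-2-(4-allyl-2,6-dimethoxyphenoxy)-1-(3,4,5-trimethoxyphenyl)propane-1,3-diol
Product: 12 (2R,3S)-2-(4-allyl-2,6-dimethoxyphenoxy)-3-hydroxy-3-(3,4,5-trimethoxyphenyl)propyl 4-methylbenzenesulfonate
Conditions: TsCl (1.1 equiv), Et3N, DMAP (cat.), CH2Cl2, 0 °C
Reagents that add atoms: p-toluenesulfonyl chloride, Cc1ccc(cc1)S(=O)(=O)Cl
Why: Selective tosylation of the primary C9 hydroxyl over the hindered secondary benzylic C7 hydroxyl with a small excess of sulfonyl chloride at low temperature (steric discrimination in sulfonate ester formation), with no stereocentre affected.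

Step 7
Reactants: 12 (2R,3S)-2-(4-allyl-2,6-dimethoxyphenoxy)-3-hydroxy-3-(3,4,5-trimethoxyphenyl)propyl 4-methylbenzenesulfonate
Product: 13 (1S,2R)-2-(4-allyl-2,6-dimethoxyphenoxy)-1-(3,4,5-trimethoxyphenyl)propan-1-ol (7S,8R, erythro)
Conditions: LiBHEt3 (2.5 equiv), THF, 0 °C to rt; then H2O
Reagents that add atoms: none
Why: SN2 displacement of the primary tosylate by hydride from LiBHEt3 (reductive removal of a sulfonate) turns C9 into the methyl group, the first equivalent of hydride only deprotonating the C7 hydroxyl, while the alkene and the aryl ethers are inert and C7 and C8 keep their configuration because neither takes part.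

Compound list
1 | 4-allyl-2,6-dimethoxyphenol | C=CCc1cc(OC)c(O)c(OC)c1 | starting material
2 | ethyl bromoacetate | CCOC(=O)CBr | starting material
3 | ethyl 2-(4-allyl-2,6-dimethoxyphenoxy)acetate | C=CCc1cc(OC)c(OCC(=O)OCC)c(OC)c1 | intermediate
4 | 2-(4-allyl-2,6-dimethoxyphenoxy)acetic acid | C=CCc1cc(OC)c(OCC(=O)O)c(OC)c1 | intermediate
5 | (R)-4-benzyloxazolidin-2-one | O=C1N[C@H](Cc2ccccc2)CO1 | starting material
6 | 2-(4-allyl-2,6-dimethoxyphenoxy)acetic pivalic anhydride | C=CCc1cc(OC)c(OCC(=O)OC(=O)C(C)(C)C)c(OC)c1 | intermediate (not isolated)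
7 | (R)-3-[2-(4-allyl-2,6-dimethoxyphenoxy)acetyl]-4-benzyloxazolidin-2-one | C=CCc1cc(OC)c(OCC(=O)N2[C@H](Cc3ccccc3)COC2=O)c(OC)c1 | intermediate
8 | 3,4,5-trimethoxybenzaldehyde | COc1cc(C=O)cc(OC)c1OC | starting material
9 | (R)-3-[(2S,3S)-2-(4-allyl-2,6-dimethoxyphenoxy)-3-(3,4,5-trimethoxyphenyl)-3-(trimethylsilyloxy)propanoyl]-4-benzyloxazolidin-2-one | C=CCc1cc(OC)c(O[C@H](C(=O)N2[C@H](Cc3ccccc3)COC2=O)[C@@H](O[Si](C)(C)C)c2cc(OC)c(OC)c(OC)c2)c(OC)c1 | intermediate (not isolated)
10 | (R)-3-[(2S,3S)-2-(4-allyl-2,6-dimethoxyphenoxy)-3-hydroxy-3-(3,4,5-trimethoxyphenyl)propanoyl]-4-benzyloxazolidin-2-one | C=CCc1cc(OC)c(O[C@H](C(=O)N2[C@H](Cc3ccccc3)COC2=O)[C@@H](O)c2cc(OC)c(OC)c(OC)c2)c(OC)c1 | intermediate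
11 | (1S,2R)-2-(4-allyl-2,6-dimethoxyphenoxy)-1-(3,4,5-trimethoxyphenyl)propane-1,3-diol | C=CCc1cc(OC)c(O[C@H](CO)[C@@H](O)c2cc(OC)c(OC)c(OC)c2)c(OC)c1 | intermediate
12 | (2R,3S)-2-(4-allyl-2,6-dimethoxyphenoxy)-3-hydroxy-3-(3,4,5-trimethoxyphenyl)propyl 4-methylbenzenesulfonate | C=CCc1cc(OC)c(O[C@H](COS(=O)(=O)c2ccc(C)cc2)[C@@H](O)c2cc(OC)c(OC)c(OC)c2)c(OC)c1 | intermediate
13 | (1S,2R)-2-(4-allyl-2,6-dimethoxyphenoxy)-1-(3,4,5-trimethoxyphenyl)propan-1-ol | C=CCc1cc(OC)c(O[C@H](C)[C@@H](O)c2cc(OC)c(OC)c(OC)c2)c(OC)c1 | target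

Total step count: 7
Longest linear sequence: 7 steps (1 to 13; aldehyde 8 enters at step 4)

Steps most likely to fail

Step 4. What may go wrong: slow or incomplete soft enolisation, competing coordination of the aryloxy oxygen to magnesium that erodes the anti preference or the facial bias, and retro-aldol equilibration before the aldolate is silylated. The fallback sets out from acid 4 and comes back at target 13. Acid 4 is coupled through the same mixed anhydride 6 to commercial (S)-4-benzyloxazolidin-2-one (PivCl, Et3N, LiCl, THF) to give (S)-3-[2-(4-allyl-2,6-dimethoxyphenoxy)acetyl]-4-benzyloxazolidin-2-one F1. Its dibutylboron Z-enolate (Bu2BOTf, iPr2NEt, CH2Cl2, −78 °C) adds to aldehyde 8 through the closed chair transition state of the Evans syn aldol, a reaction established for aryloxyacetyl imides. It should give (S)-3-[(2S,3R)-2-(4-allyl-2,6-dimethoxyphenoxy)-3-hydroxy-3-(3,4,5-trimethoxyphenyl)propanoyl]-4-benzyloxazolidin-2-one F2, in which C8 already has the arrangement of the target and C7 is epimeric. The end game of steps 5 to 7 (LiBH4; TsCl; LiBHEt3) then leads through (1R,2R)-2-(4-allyl-2,6-dimethoxyphenoxy)-1-(3,4,5-trimethoxyphenyl)propane-1,3-diol F3 and (2R,3R)-2-(4-allyl-2,6-dimethoxyphenoxy)-3-hydroxy-3-(3,4,5-trimethoxyphenyl)propyl 4-methylbenzenesulfonate F4 to the threo alcohol (1R,2R)-2-(4-allyl-2,6-dimethoxyphenoxy)-1-(3,4,5-trimethoxyphenyl)propan-1-ol F5. Mitsunobu inversion at C7 (4-nitrobenzoic acid, PPh3, DIAD, THF, 0 °C) gives (1S,2R)-2-(4-allyl-2,6-dimethoxyphenoxy)-1-(3,4,5-trimethoxyphenyl)propyl 4-nitrobenzoate F6, and methanolysis (K2CO3, MeOH, rt) releases 13.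

Step 7. What may go wrong: the C7 alkoxide generated by the hydride closes an oxetane onto C9, or elimination competes, before hydride displaces the sulfonate. The fallback sets out from tosylate 12 and comes back at target 13. The C7 hydroxyl is capped first (Et3SiCl, imidazole, DMF, rt) to give (2R,3S)-2-(4-allyl-2,6-dimethoxyphenoxy)-3-(triethylsilyloxy)-3-(3,4,5-trimethoxyphenyl)propyl 4-methylbenzenesulfonate F7. LiBHEt3 in THF then reduces the sulfonate with no alkoxide present and should give triethyl{[(1S,2R)-2-(4-allyl-2,6-dimethoxyphenoxy)-1-(3,4,5-trimethoxyphenyl)propyl]oxy}silane F8. Bu4NF in THF, a fluoride source without acid, frees 13.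

Step 6. What may go wrong: loss of site selectivity, that is sulfonylation of both hydroxyls or of the benzylic one, whose sulfonate would ionise. The fallback sets out from diol 11 and comes back at target 13, bypassing 12. The primary hydroxyl alone is converted into the iodide under Appel-type conditions (I2, PPh3, imidazole, CH2Cl2, 0 °C), which discriminate strongly between primary and secondary alcohols, to give (1S,2S)-2-(4-allyl-2,6-dimethoxyphenoxy)-3-iodo-1-(3,4,5-trimethoxyphenyl)propan-1-ol F9; its C8 descriptor changes only because CH2I outranks C7. Radical-chain reduction under neutral conditions (Bu3SnH, AIBN, toluene, 80 °C) then gives 13 without any alkoxide being formed.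

Further compounds
F1 | step 4 | (S)-3-[2-(4-allyl-2,6-dimethoxyphenoxy)acetyl]-4-benzyloxazolidin-2-one | C=CCc1cc(OC)c(OCC(=O)N2[C@@H](Cc3ccccc3)COC2=O)c(OC)c1
F2 | step 4 | (S)-3-[(2S,3R)-2-(4-allyl-2,6-dimethoxyphenoxy)-3-hydroxy-3-(3,4,5-trimethoxyphenyl)propanoyl]-4-benzyloxazolidin-2-one | C=CCc1cc(OC)c(O[C@H](C(=O)N2[C@@H](Cc3ccccc3)COC2=O)[C@H](O)c2cc(OC)c(OC)c(OC)c2)c(OC)c1
F3 | step 4 | (1R,2R)-2-(4-allyl-2,6-dimethoxyphenoxy)-1-(3,4,5-trimethoxyphenyl)propane-1,3-diol | C=CCc1cc(OC)c(O[C@H](CO)[C@H](O)c2cc(OC)c(OC)c(OC)c2)c(OC)c1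
F4 | step 4 | (2R,3R)-2-(4-allyl-2,6-dimethoxyphenoxy)-3-hydroxy-3-(3,4,5-trimethoxyphenyl)propyl 4-methylbenzenesulfonate | C=CCc1cc(OC)c(O[C@H](COS(=O)(=O)c2ccc(C)cc2)[C@H](O)c2cc(OC)c(OC)c(OC)c2)c(OC)c1
F5 | step 4 | (1R,2R)-2-(4-allyl-2,6-dimethoxyphenoxy)-1-(3,4,5-trimethoxyphenyl)propan-1-ol | C=CCc1cc(OC)c(O[C@H](C)[C@H](O)c2cc(OC)c(OC)c(OC)c2)c(OC)c1
F6 | step 4 | (1S,2R)-2-(4-allyl-2,6-dimethoxyphenoxy)-1-(3,4,5-trimethoxyphenyl)propyl 4-nitrobenzoate | C=CCc1cc(OC)c(O[C@H](C)[C@@H](OC(=O)c2ccc(cc2)[N+](=O)[O-])c2cc(OC)c(OC)c(OC)c2)c(OC)c1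
F7 | step 7 | (2R,3S)-2-(4-allyl-2,6-dimethoxyphenoxy)-3-(triethylsilyloxy)-3-(3,4,5-trimethoxyphenyl)propyl 4-methylbenzenesulfonate | C=CCc1cc(OC)c(O[C@H](COS(=O)(=O)c2ccc(C)cc2)[C@@H](O[Si](CC)(CC)CC)c2cc(OC)c(OC)c(OC)c2)c(OC)c1
F8 | step 7 | triethyl{[(1S,2R)-2-(4-allyl-2,6-dimethoxyphenoxy)-1-(3,4,5-trimethoxyphenyl)propyl]oxy}silane | C=CCc1cc(OC)c(O[C@H](C)[C@@H](O[Si](CC)(CC)CC)c2cc(OC)c(OC)c(OC)c2)c(OC)c1
F9 | step 6 | (1S,2S)-2-(4-allyl-2,6-dimethoxyphenoxy)-3-iodo-1-(3,4,5-trimethoxyphenyl)propan-1-ol | C=CCc1cc(OC)c(O[C@H](CI)[C@@H](O)c2cc(OC)c(OC)c(OC)c2)c(OC)c1
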